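## Retrosynthetic overview

1. The three phenols are released last from a tris(methoxymethyl) ether of the target; all earlier chemistry runs on MOM-protected rings.
2. Ring C (the pyranone of the flavanone) is cut at C3–C4 and at O1–C2. This gives a ring-A salicylaldehyde (formyl carbon = C4, free ortho-hydroxyl = O1) and a ring-B terminal aryl alkyne (its two sp carbons = C2 and C3). Forward, a rhodium hydroacylation and a catalyst-controlled oxa-Michael closure are run in one flask.
3. Enabling feature: the ortho-hydroxyaryl ketone of rings A/C (O1 on C8a beside C4=O on C4a, with benzylic C2 β to C4). The same phenol first anchors rhodium at the formyl C–H bond and then is the nucleophile for C2.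
4. The alkyne comes from an aryl bromide (Sonogashira coupling); ring D (the 2,2-dimethylpyranone) from a Kabbe condensation of a 5-bromo-2-hydroxyacetophenone with acetone; the bromine from phenol-directed bromination of mono-MOM-protected 2',3'-dihydroxyacetophenone.
5. Order of ring formation: rings A and B are purchased arenes, ring D is closed first (step 3), ring C last (step 7).

Key step: step 7

Assumption: the sense of induction of cinchona-derived bifunctional catalysts on the 2'-hydroxychalcone of the key step cannot be predicted with certainty. The quinidine-derived thiourea is written for 2S; its quinine-derived pseudoenantiomer would replace it without other change if the sense proved opposite.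

## Route

Step 1
Reactants: 1 1-(2,3-dihydroxyphenyl)ethan-1-one (2',3'-dihydroxyacetophenone)
Product: 2 1-[2-hydroxy-3-(methoxymethoxy)phenyl]ethan-1-one
Conditions: MOMCl (1.05 equiv), i-Pr2NEt (1.5 equiv), CH2Cl2, 0 °C
Reagents that add atoms: chloromethyl methyl ether (MOMCl), COCCl
Why: Selective O-alkylation (MOM acetal formation) should occur at the 3-hydroxyl, because the 2-hydroxyl is held in a six-membered hydrogen bond to the acetyl carbonyl and is the less acidic and less nucleophilic of the two.

Step 2
Reactants: 2 1-[2-hydroxy-3-(methoxymethoxy)phenyl]ethan-1-one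
Product: 3 1-[5-bromo-2-hydroxy-3-(methoxymethoxy)phenyl]ethan-1-one
Conditions: NBS (1.0 equiv), MeCN, 0 °C to rt
Reagents that add atoms: N-bromosuccinimide, O=C1CCC(=O)N1Br
Why: Electrophilic aromatic bromination should go para to the free phenol (C5), since both ortho positions of the phenol are occupied and C5 is also meta to the deactivating acetyl group.

Step 3
Reactants: 3 1-[5-bromo-2-hydroxy-3-(methoxymethoxy)phenyl]ethan-1-one
Product: 5 6-bromo-8-(methoxymethoxy)-2,2-dimethyl-2,3-dihydro-4H-chromen-4-one, via ring-open enone 4 (not isolated)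
Conditions: acetone (5 equiv), pyrrolidine (0.5 equiv), MeOH, 60 °C
Reagents that add atoms: acetone, CC(C)=O
Why: Kabbe condensation, in which pyrrolidine-mediated crossed aldol condensation of the methyl ketone with acetone gives the β,β-dimethyl enone 4 and the ortho phenol then closes ring D by 6-endo-trig oxa-Michael addition.

Step 4
Reactants: 5 6-bromo-8-(methoxymethoxy)-2,2-dimethyl-2,3-dihydro-4H-chromen-4-one
Product: 6 8-(methoxymethoxy)-2,2-dimethyl-6-[(trimethylsilyl)ethynyl]-2,3-dihydro-4H-chromen-4-one
Conditions: Pd(PPh3)2Cl2 (3 mol %), CuI (6 mol %), Et3N/THF, 65 °C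
Reagents that add atoms: ethynyltrimethylsilane, C#C[Si](C)(C)C
Why: Sonogashira coupling (oxidative addition of zerovalent palladium into the aryl bromide, copper acetylide transmetalation, reductive elimination) should tolerate the ketone, the acetal and ring D.

Step 5
Reactants: 6 8-(methoxymethoxy)-2,2-dimethyl-6-[(trimethylsilyl)ethynyl]-2,3-dihydro-4H-chromen-4-one
Product: 7 6-ethynyl-8-(methoxymethoxy)-2,2-dimethyl-2,3-dihydro-4H-chromen-4-one
Conditions: K2CO3 (0.2 equiv), MeOH, rt
Reagents that add atoms: none
Why: Base-catalysed methanolysis of the C(sp)–Si bond should free the terminal alkyne under conditions too mild to open ring D or touch the MOM ether.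

Step 6
Reactants: 8 2,4,6-trihydroxybenzaldehyde
Product: 9 2-hydroxy-4,6-bis(methoxymethoxy)benzaldehyde
Conditions: MOMCl (2.2 equiv), i-Pr2NEt (3 equiv), CH2Cl2, 0 °C to rt
Reagents that add atoms: chloromethyl methyl ether (MOMCl), COCCl
Why: MOM acetal formation should stop after two alkylations, because the last ortho-hydroxyl is chelated to the formyl oxygen and unreactive toward the amine base/MOMCl system, which leaves the phenol the key step needs.

Step 7
Reactants: 9 2-hydroxy-4,6-bis(methoxymethoxy)benzaldehyde; 7 6-ethynyl-8-(methoxymethoxy)-2,2-dimethyl-2,3-dihydro-4H-chromen-4-one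
Product: 11 (2S)-5,7-bis(methoxymethoxy)-2-[8-(methoxymethoxy)-2,2-dimethyl-4-oxo-3,4-dihydro-2H-chromen-6-yl]-2,3-dihydro-4H-chromen-4-one, via (E)-2'-hydroxychalcone 10 (not isolated)
Conditions: 9 (1.2 equiv), [Rh(OMe)(cod)]2 (2.5 mol %), dppf (5.5 mol %), toluene, premix, then slow addition of 7, 80 °C; then 0 °C, quinidine-derived 3,5-bis(trifluoromethyl)phenyl thiourea (20 mol %); quench with 1 M HCl (aq)
Reagents that add atoms: none
Why: Proposed new method: the monovalent rhodium phenoxide formed from 9 should insert into the formyl C–H bond to give a five-membered acyl rhodium hydride chelate (trivalent rhodium), syn-hydrometalation of alkyne 7 then places rhodium on the terminal carbon, and C–C reductive elimination forms the C3–C4 bond and releases (E)-chalcone 10; the closest known reaction types are the rhodium-catalysed tandem alkyne hydroacylation/oxa-Michael synthesis of chroman-4-ones from salicylaldehydes and the cinchona (thio)urea-catalysed asymmetric oxa-Michael cyclisation of phenols onto aryl enones, which have not been run together as one enantioselective relay. In the second stage the quinuclidine nitrogen of the bifunctional catalyst engages the 2'-hydroxyl while the thiourea hydrogen-bonds the enone carbonyl, and the phenol oxygen adds to the β-carbon to form the O1–C2 bond. Ring C closes in the 6-endo-trig mode. The C2 stereocentre is set under catalyst control, the chiral pocket differentiating the two faces of the enone β-carbon, with 2S assigned to the quinidine-derived catalyst. The step needs chemoselective C–H insertion without decarbonylation, secured by the ortho-hydroxyl of 9 as chelating anchor, and linear regioselectivity (acyl to the terminal alkyne carbon), secured by the unsubstituted alkyne terminus of 7 that takes the metal while hydride goes to the aryl-bearing carbon. It also needs the catalysed closure to outrun racemic background cyclisation, secured by the hydrogen-bonded, unactivated enone of 10 (slow to close uncatalysed in toluene), the base-free methoxide precatalyst, low temperature and the acid quench before reversible ring opening can set in.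

Step 8
Reactants: 11 (2S)-5,7-bis(methoxymethoxy)-2-[8-(methoxymethoxy)-2,2-dimethyl-4-oxo-3,4-dihydro-2H-chromen-6-yl]-2,3-dihydro-4H-chromen-4-one
Product: 12 (2S)-5,7-dihydroxy-2-(8-hydroxy-2,2-dimethyl-4-oxo-3,4-dihydro-2H-chromen-6-yl)-2,3-dihydro-4H-chromen-4-one
Conditions: HCl (1.25 M in MeOH), THF, 40 °C
Reagents that add atoms: none
Why: Acid-catalysed acetal exchange with methanol should remove all three MOM groups, while ring D and the C2 stereocentre, which racemises mainly through base-induced ring opening, should persist under mild acid.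

## Compound list

1 | 1-(2,3-dihydroxyphenyl)ethan-1-one | CC(=O)c1cccc(O)c1O | starting material
2 | 1-[2-hydroxy-3-(methoxymethoxy)phenyl]ethan-1-one | CC(=O)c1cccc(OCOC)c1O | intermediate
3 | 1-[5-bromo-2-hydroxy-3-(methoxymethoxy)phenyl]ethan-1-one | CC(=O)c1cc(Br)cc(OCOC)c1O | intermediate
4 | 1-[5-bromo-2-hydroxy-3-(methoxymethoxy)phenyl]-3-methylbut-2-en-1-one | CC(C)=CC(=O)c1cc(Br)cc(OCOC)c1O | intermediate (not isolated)
5 | 6-bromo-8-(methoxymethoxy)-2,2-dimethyl-2,3-dihydro-4H-chromen-4-one | CC1(C)CC(=O)c2cc(Br)cc(OCOC)c2O1 | intermediate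
6 | 8-(methoxymethoxy)-2,2-dimethyl-6-[(trimethylsilyl)ethynyl]-2,3-dihydro-4H-chromen-4-one | CC1(C)CC(=O)c2cc(C#C[Si](C)(C)C)cc(OCOC)c2O1 | intermediate
7 | 6-ethynyl-8-(methoxymethoxy)-2,2-dimethyl-2,3-dihydro-4H-chromen-4-one | CC1(C)CC(=O)c2cc(C#C)cc(OCOC)c2O1 | intermediate
8 | 2,4,6-trihydroxybenzaldehyde | O=Cc1c(O)cc(O)cc1O | starting material
9 | 2-hydroxy-4,6-bis(methoxymethoxy)benzaldehyde | O=Cc1c(O)cc(OCOC)cc1OCOC | intermediate
10 | (E)-1-[2-hydroxy-4,6-bis(methoxymethoxy)phenyl]-3-[8-(methoxymethoxy)-2,2-dimethyl-4-oxo-3,4-dihydro-2H-chromen-6-yl]prop-2-en-1-one | COCOc1cc(O)c(C(=O)/C=C/c2cc(OCOC)c3OC(C)(C)CC(=O)c3c2)c(OCOC)c1 | intermediate (not isolated)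
11 | (2S)-5,7-bis(methoxymethoxy)-2-[8-(methoxymethoxy)-2,2-dimethyl-4-oxo-3,4-dihydro-2H-chromen-6-yl]-2,3-dihydro-4H-chromen-4-one | CC1(C)CC(=O)c2cc([C@@H]3CC(=O)c4c(OCOC)cc(OCOC)cc4O3)cc(OCOC)c2O1 | intermediate
12 | (2S)-5,7-dihydroxy-2-(8-hydroxy-2,2-dimethyl-4-oxo-3,4-dihydro-2H-chromen-6-yl)-2,3-dihydro-4H-chromen-4-one | CC1(C)CC(=O)c2cc([C@@H]3CC(=O)c4c(O)cc(O)cc4O3)cc(O)c2O1 | target

## Step count and risks

Total step count: 8. Longest linear sequence: 7 steps (steps 1, 2, 3, 4, 5, 7, 8).

Steps most likely to fail: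

**Step 7 (proposed new method).** The oxa-Michael stage may show poor facial discrimination, because the enone offers the catalyst only one carbonyl to bind. Reversible ring opening may erode enantiopurity. In the first stage, branched hydroacylation or rhodium-induced alkyne oligomerisation may compete. The fallback uses known chemistry and forms the C2–aryl bond instead. It sets out from bromide 5. Pd(OAc)2/XPhos-catalysed borylation with tetrahydroxydiboron (KOAc, EtOH, 80 °C) should give [8-(methoxymethoxy)-2,2-dimethyl-4-oxo-3,4-dihydro-2H-chromen-6-yl]boronic acid F1. Commercial 5,7-dihydroxy-4H-chromen-4-one with NaH/MOMCl in DMF should give 5,7-bis(methoxymethoxy)-4H-chromen-4-one F2. Enantioselective conjugate addition of F1 to F2 with Pd(OCOCF3)2 and the enantiomer of t-BuPyOX that delivers 2S (NH4PF6, H2O, ClCH2CH2Cl, 60 °C), an established flavanone synthesis, comes back to the route at 11.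

**Step 1.** Discrimination between the two catechol hydroxyls may be incomplete, with double alkylation or alkylation at O2. The fallback sets out from 1. Exhaustive alkylation (NaH, MOMCl, DMF, 0 °C) should give 1-[2,3-bis(methoxymethoxy)phenyl]ethan-1-one F3. The acetal ortho to the acetyl group is then removed selectively by carbonyl-assisted cleavage (catalytic HCl, MeOH, 0 °C to rt), which comes back to the route at 2.

**Step 8.** Acid may promote reversible opening of ring C, with loss of configurational integrity at C2, and the released methoxymethyl cation may alkylate the electron-rich ring A. The fallback is a benzyl ether series ending in neutral hydrogenolysis; it sets out from 1 and 8 and comes back at 12.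
- 1 with BnBr/K2CO3 in DMF should give 1-[3-(benzyloxy)-2-hydroxyphenyl]ethan-1-one F4.
- NBS in MeCN should give 1-[3-(benzyloxy)-5-bromo-2-hydroxyphenyl]ethan-1-one F5.
- Kabbe condensation with acetone/pyrrolidine should pass through 1-[3-(benzyloxy)-5-bromo-2-hydroxyphenyl]-3-methylbut-2-en-1-one F6 (not isolated) to 8-(benzyloxy)-6-bromo-2,2-dimethyl-2,3-dihydro-4H-chromen-4-one F7.
- Sonogashira coupling with ethynyltrimethylsilane should give 8-(benzyloxy)-2,2-dimethyl-6-[(trimethylsilyl)ethynyl]-2,3-dihydro-4H-chromen-4-one F8.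
- K2CO3/MeOH should give 8-(benzyloxy)-6-ethynyl-2,2-dimethyl-2,3-dihydro-4H-chromen-4-one F9.
- 8 with BnBr (2.1 equiv)/K2CO3 in DMF should give 2,4-bis(benzyloxy)-6-hydroxybenzaldehyde F10.
- The conditions of step 7 applied to F10 and F9 should pass through (E)-1-[2,4-bis(benzyloxy)-6-hydroxyphenyl]-3-[8-(benzyloxy)-2,2-dimethyl-4-oxo-3,4-dihydro-2H-chromen-6-yl]prop-2-en-1-one F11 (not isolated) to (2S)-5,7-bis(benzyloxy)-2-[8-(benzyloxy)-2,2-dimethyl-4-oxo-3,4-dihydro-2H-chromen-6-yl]-2,3-dihydro-4H-chromen-4-one F12.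
- H2 (1 atm), Pd/C, EtOAc/MeOH, rt should then give 12.

Further compounds
F1 | step 7 | [8-(methoxymethoxy)-2,2-dimethyl-4-oxo-3,4-dihydro-2H-chromen-6-yl]boronic acid | CC1(C)CC(=O)c2cc(B(O)O)cc(OCOC)c2O1
F2 | step 7 | 5,7-bis(methoxymethoxy)-4H-chromen-4-one | O=c1ccoc2cc(OCOC)cc(OCOC)c12
F3 | step 1 | 1-[2,3-bis(methoxymethoxy)phenyl]ethan-1-one | CC(=O)c1cccc(OCOC)c1OCOC
F4 | step 8 | 1-[3-(benzyloxy)-2-hydroxyphenyl]ethan-1-one | CC(=O)c1cccc(OCc2ccccc2)c1O
F5 | step 8 | 1-[3-(benzyloxy)-5-bromo-2-hydroxyphenyl]ethan-1-one | CC(=O)c1cc(Br)cc(OCc2ccccc2)c1O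
F6 | step 8 | 1-[3-(benzyloxy)-5-bromo-2-hydroxyphenyl]-3-methylbut-2-en-1-one | CC(C)=CC(=O)c1cc(Br)cc(OCc2ccccc2)c1O
F7 | step 8 | 8-(benzyloxy)-6-bromo-2,2-dimethyl-2,3-dihydro-4H-chromen-4-one | CC1(C)CC(=O)c2cc(Br)cc(OCc3ccccc3)c2O1
F8 | step 8 | 8-(benzyloxy)-2,2-dimethyl-6-[(trimethylsilyl)ethynyl]-2,3-dihydro-4H-chromen-4-one | CC1(C)CC(=O)c2cc(C#C[Si](C)(C)C)cc(OCc3ccccc3)c2O1
F9 | step 8 | 8-(benzyloxy)-6-ethynyl-2,2-dimethyl-2,3-dihydro-4H-chromen-4-one | CC1(C)CC(=O)c2cc(C#C)cc(OCc3ccccc3)c2O1
F10 | step 8 | 2,4-bis(benzyloxy)-6-hydroxybenzaldehyde | O=Cc1c(O)cc(OCc2ccccc2)cc1OCc1ccccc1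
F11 | step 8 | (E)-1-[2,4-bis(benzyloxy)-6-hydroxyphenyl]-3-[8-(benzyloxy)-2,2-dimethyl-4-oxo-3,4-dihydro-2H-chromen-6-yl]prop-2-en-1-one | O=C(/C=C/c1cc(OCc2ccccc2)c2OC(C)(C)CC(=O)c2c1)c1c(O)cc(OCc2ccccc2)cc1OCc1ccccc1
F12 | step 8 | (2S)-5,7-bis(benzyloxy)-2-[8-(benzyloxy)-2,2-dimethyl-4-oxo-3,4-dihydro-2H-chromen-6-yl]-2,3-dihydro-4H-chromen-4-one | CC1(C)CC(=O)c2cc([C@@H]3CC(=O)c4c(OCc5ccccc5)cc(OCc5ccccc5)cc4O3)cc(OCc3ccccc3)c2O1
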